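**Retrosynthetic overview**

1. The target is the trans-(3R,4R) lactone (ring O1, C2=O, C3 with the 4-hydroxy-3-methoxybenzyl arm, C4 with the 3-hydroxy-4-methoxybenzyl arm, C5H2). The last operations are O-debenzylation and, before it, loss of a helper CO2Et on C3 with equilibration to trans.
2. Key disconnection: the bond from the ipso carbon of the 3-hydroxy-4-methoxyphenyl ring to the benzylic CH2 on C4, cut together with the C3–CH2(aryl) bond. An aryl-copper reagent opens a cyclopropane-fused lactone at its CH2, and the C3 enolate released is benzylated in the same flask (three components, two C–C bonds).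
3. Enabling feature: C3 is the enolisable carbon between C2=O and C4, and C4 carries the ArCH2 arm. C3, C4 and that CH2 can therefore be closed to a cyclopropane fused to the γ-lactone (a 3-oxabicyclo[3.1.0]hexan-2-one). A CO2Et on the ring-fusion carbon (the future C3) turns the cyclopropane CH2 into a homo-Michael acceptor.
4. Ring order: cyclopropane, then γ-lactone, both in one operation from (R)-epichlorohydrin and diethyl malonate. The cyclopropane is opened in the key step, the lactone persists, and both benzene rings are bought.
5. Stereochemistry: C4 comes from the epichlorohydrin stereocentre and is not touched again; C3 is set last, under thermodynamic control.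

Key step: step 4

**Step 1**
Reactants: 1 (R)-epichlorohydrin; 2 diethyl malonate
Product: 4 ethyl (1S,5R)-2-oxo-3-oxabicyclo[3.1.0]hexane-1-carboxylate, via diethyl (R)-2-(oxiran-2-ylmethyl)malonate 3 (not isolated)
Conditions: NaOEt (1.0 equiv), EtOH, 0 °C → reflux
Reagents that add atoms: none
Why: Malonate alkylation cascade: the malonate anion opens the epoxide at its CH2, the alkoxide displaces chloride to give the transposed epoxide 3, a second deprotonation closes the cyclopropane by 3-exo-tet attack with inversion at the stereocentre, and the resulting alkoxide lactonises onto the cis ester, so C5 of 4 (the future C4 of the target) derives its R configuration from the epichlorohydrin centre.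

**Step 2**
Reactants: 5 5-bromo-2-methoxyphenol
Product: 6 2-(benzyloxy)-4-bromo-1-methoxybenzene
Conditions: BnBr, K2CO3, DMF, rt
Reagents that add atoms: benzyl bromide, BrCc1ccccc1
Why: Williamson ether synthesis on the phenoxide; the benzyl ether survives Grignard formation and the later dealkoxycarbonylation and is removed by hydrogenolysis at the end.

**Step 3**
Reactants: 7 [4-(benzyloxy)-3-methoxyphenyl]methanol
Product: 8 1-(benzyloxy)-4-(bromomethyl)-2-methoxybenzene
Conditions: PBr3 (0.4 equiv), Et2O, 0 °C
Reagents that add atoms: phosphorus tribromide, BrP(Br)Br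
Why: Conversion of a primary benzylic alcohol into the bromide through its phosphite ester (SN2); no stereocentre is involved and the bromide is used directly.

**Step 4**
Reactants: 6 2-(benzyloxy)-4-bromo-1-methoxybenzene; 4 ethyl (1S,5R)-2-oxo-3-oxabicyclo[3.1.0]hexane-1-carboxylate; 8 1-(benzyloxy)-4-(bromomethyl)-2-methoxybenzene
Product: 11 ethyl (3R,4R)-3-[4-(benzyloxy)-3-methoxybenzyl]-4-[3-(benzyloxy)-4-methoxybenzyl]-2-oxotetrahydrofuran-3-carboxylate, via [3-(benzyloxy)-4-methoxyphenyl]magnesium bromide 9 (not isolated), via bromomagnesium lactone enolate 10 (not isolated)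
Conditions: 6, Mg, THF, 45 °C; then added to 4 (1.1 equiv), CuI (10 mol%), THF, −30 → 0 °C; then 8, DMPU, 0 → 40 °C
Reagents that add atoms: none
Why: Mechanism: the Grignard reagent 9 transmetalates to an aryl-copper(I) species that attacks the unsubstituted cyclopropane carbon (C6) of 4 in an SN2-like, strain-driven homo-conjugate (1,5-) addition, cleaving the C1–C6 bond that is polarised by the lactone and ester carbonyls on C1; this forms the aryl–CH2 bond and sets free the chelated bromomagnesium β-dicarbonyl enolate 10, which after addition of DMPU is C-benzylated by the electron-rich benzylic bromide 8. The closest known reaction types are the copper-catalysed Grignard ring opening of cyclopropane-1,1-dicarbonyl compounds (homo-Michael addition) and the conjugate-addition/enolate-alkylation tandem. No ring is closed: the three-membered ring is opened and the γ-lactone is kept. The C4 centre of 11 is the former C5 of 4 and keeps its configuration because bond formation takes place at the neighbouring CH2, while the new quaternary C3 should arise mainly by benzylation anti to the C4 arm, a ratio that is immaterial since C3 is reset in step 5. The step needs attack at CH2 and not at the ring-fusion CH (secured by the lower substitution of C6 and by retention of the five-membered lactone), 1,5- instead of carbonyl addition (soft organocopper at low temperature; once the ring has opened both carbonyls are masked as the enolate) and C- instead of O-alkylation (soft benzylic bromide, carbon-centred β-dicarbonyl enolate). A small excess of 4 makes sure that no arylmetal is left to couple with 8 when the bromide is added.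

**Step 5**
Reactants: 11 ethyl (3R,4R)-3-[4-(benzyloxy)-3-methoxybenzyl]-4-[3-(benzyloxy)-4-methoxybenzyl]-2-oxotetrahydrofuran-3-carboxylate
Product: 13 (3R,4R)-3-[4-(benzyloxy)-3-methoxybenzyl]-4-[3-(benzyloxy)-4-methoxybenzyl]dihydrofuran-2(3H)-one, via cis-(3S,4R)-lactone 12 (not isolated)
Conditions: LiCl, H2O, DMSO, 150 °C; then NaOMe (cat.), MeOH, 50 °C; AcOH
Reagents that add atoms: none
Why: Krapcho dealkoxycarbonylation (chloride SN2 at the ethyl group, loss of CO2, protonation of the lactone enolate) followed by base equilibration through the enolate: the trans-3,4-dibenzyl lactone is the more stable epimer, so whatever 12 is formed by protonation anti to the C4 arm should be funnelled to 13 with C3 = R, while the non-enolisable C4 is untouched.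

**Step 6**
Reactants: 13 (3R,4R)-3-[4-(benzyloxy)-3-methoxybenzyl]-4-[3-(benzyloxy)-4-methoxybenzyl]dihydrofuran-2(3H)-one
Product: 14 (3R,4R)-3-(4-hydroxy-3-methoxybenzyl)-4-(3-hydroxy-4-methoxybenzyl)dihydrofuran-2(3H)-one
Conditions: H2 (1 atm), 10% Pd/C, EtOAc–EtOH, rt
Reagents that add atoms: none
Why: Catalytic hydrogenolysis of the two benzyl aryl ethers; the lactone, the aryl methyl ethers and the heteroatom-free benzylic CH2 groups are inert under these neutral conditions, so both stereocentres are preserved.

**Compound list**

1 | (R)-epichlorohydrin | ClC[C@H]1CO1 | starting material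
2 | diethyl malonate | CCOC(=O)CC(=O)OCC | starting material
3 | diethyl (R)-2-(oxiran-2-ylmethyl)malonate | CCOC(=O)C(C[C@@H]1CO1)C(=O)OCC | intermediate
4 | ethyl (1S,5R)-2-oxo-3-oxabicyclo[3.1.0]hexane-1-carboxylate | CCOC(=O)[C@]12C[C@H]1COC2=O | intermediate
5 | 5-bromo-2-methoxyphenol | COc1ccc(Br)cc1O | starting material
6 | 2-(benzyloxy)-4-bromo-1-methoxybenzene | COc1ccc(Br)cc1OCc1ccccc1 | intermediate
7 | [4-(benzyloxy)-3-methoxyphenyl]methanol | COc1cc(CO)ccc1OCc1ccccc1 | starting material
8 | 1-(benzyloxy)-4-(bromomethyl)-2-methoxybenzene | COc1cc(CBr)ccc1OCc1ccccc1 | intermediate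
9 | [3-(benzyloxy)-4-methoxyphenyl]magnesium bromide | COc1ccc([Mg]Br)cc1OCc1ccccc1 | intermediate
10 | bromomagnesium enolate of ethyl (4R)-4-[3-(benzyloxy)-4-methoxybenzyl]-2-oxotetrahydrofuran-3-carboxylate | CCOC(=O)C1=C(O[Mg]Br)OC[C@@H]1Cc2ccc(OC)c(OCc3ccccc3)c2 | intermediate
11 | ethyl (3R,4R)-3-[4-(benzyloxy)-3-methoxybenzyl]-4-[3-(benzyloxy)-4-methoxybenzyl]-2-oxotetrahydrofuran-3-carboxylate (expected major C3 epimer) | CCOC(=O)[C@@]1(Cc2ccc(OCc3ccccc3)c(OC)c2)[C@@H](Cc2ccc(OC)c(OCc3ccccc3)c2)COC1=O | intermediate
12 | (3S,4R)-3-[4-(benzyloxy)-3-methoxybenzyl]-4-[3-(benzyloxy)-4-methoxybenzyl]dihydrofuran-2(3H)-one (cis epimer) | COc1ccc(C[C@H]2COC(=O)[C@H]2Cc2ccc(OCc3ccccc3)c(OC)c2)cc1OCc1ccccc1 | intermediate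
13 | (3R,4R)-3-[4-(benzyloxy)-3-methoxybenzyl]-4-[3-(benzyloxy)-4-methoxybenzyl]dihydrofuran-2(3H)-one | COc1ccc(C[C@H]2COC(=O)[C@@H]2Cc2ccc(OCc3ccccc3)c(OC)c2)cc1OCc1ccccc1 | intermediate
14 | (3R,4R)-3-(4-hydroxy-3-methoxybenzyl)-4-(3-hydroxy-4-methoxybenzyl)dihydrofuran-2(3H)-one | COc1ccc(C[C@H]2COC(=O)[C@@H]2Cc2ccc(O)c(OC)c2)cc1O | target

**Step count and risks**

Total step count: 6. Longest linear sequence: 4 steps (steps 1, 4, 5, 6).

Steps most likely to fail:

Step 4. The second half of the one-pot operation is the weak point. The tightly chelated bromomagnesium enolate may be alkylated too slowly, so that O-alkylation or coupling of residual arylmetal with the benzylic bromide competes. The fallback gives up the three-component union and stages the two C–C bonds separately. It sets out from 4: the copper-catalysed opening with 9 is run alone and quenched with dilute HCl to give ethyl (3S,4R)-4-[3-(benzyloxy)-4-methoxybenzyl]-2-oxotetrahydrofuran-3-carboxylate F1, which is isolated as a C–H acid. F1 is then benzylated with 8 as its potassium enolate in a classical malonic-ester alkylation (K2CO3, acetone, reflux). The fallback comes back to the route at 11.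

Step 5. Protonation of the lactone enolate under kinetic control takes place anti to the C4 arm and leads to the cis series, and the base equilibration may not carry the mixture fully to trans. The hindered quaternary ethyl ester may also call for temperatures at which chloride attacks the lactone at C5. The fallback changes the order of events so that C3 is set by kinetic alkylation instead of protonation. It sets out from 4 and passes through ethyl (3S,4R)-4-[3-(benzyloxy)-4-methoxybenzyl]-2-oxotetrahydrofuran-3-carboxylate F1 (made as described for step 4). F1, which carries a tertiary C–H and is dealkoxycarbonylated easily (LiCl, wet DMSO, 140 °C), gives (4R)-4-[3-(benzyloxy)-4-methoxybenzyl]dihydrofuran-2(3H)-one F2. The lithium enolate of F2 (LiHMDS, THF, −78 °C) is alkylated with 8 anti to the C4 arm, the classical trans-selective construction of dibenzylbutyrolactones. The fallback comes back to the route at 13, so 11 and 12 are never made.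

Step 1. Direct displacement of chloride by the malonate anion, competing with opening of the epoxide first, leads into the enantiomeric series and erodes the enantiomeric purity of 4. The fallback uses an electrophile with unambiguous regiochemistry and sets out from 2. Commercial (R)-3-(benzyloxy)propane-1,2-diol is converted with SOCl2/Et3N into (4S)-4-[(benzyloxy)methyl]-1,3,2-dioxathiolane 2-oxide F3 and oxidised (RuCl3 cat., NaIO4) to (4S)-4-[(benzyloxy)methyl]-1,3,2-dioxathiolane 2,2-dioxide F4. Double alkylation of 2 with F4 (NaH, 2 equiv, DME) takes place first at the primary carbon and then, with inversion, at the secondary carbon, giving diethyl (2R)-2-[(benzyloxy)methyl]cyclopropane-1,1-dicarboxylate F5. Hydrogenolysis (H2, Pd/C) frees diethyl (2R)-2-(hydroxymethyl)cyclopropane-1,1-dicarboxylate F6, which lactonises onto the cis ester (cat. TsOH). The fallback comes back to the route at 4.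

**Further compounds**

F1 | step 4 | ethyl (3S,4R)-4-[3-(benzyloxy)-4-methoxybenzyl]-2-oxotetrahydrofuran-3-carboxylate | CCOC(=O)[C@H]1C(=O)OC[C@@H]1Cc2ccc(OC)c(OCc3ccccc3)c2
F2 | step 5 | (4R)-4-[3-(benzyloxy)-4-methoxybenzyl]dihydrofuran-2(3H)-one | O=C1C[C@@H](Cc2ccc(OC)c(OCc3ccccc3)c2)CO1
F3 | step 1 | (4S)-4-[(benzyloxy)methyl]-1,3,2-dioxathiolane 2-oxide (mixture at sulfur) | O=S1OC[C@H](COCc2ccccc2)O1
F4 | step 1 | (4S)-4-[(benzyloxy)methyl]-1,3,2-dioxathiolane 2,2-dioxide | O=S1(=O)OC[C@H](COCc2ccccc2)O1
F5 | step 1 | diethyl (2R)-2-[(benzyloxy)methyl]cyclopropane-1,1-dicarboxylate | CCOC(=O)C1(C(=O)OCC)C[C@H]1COCc1ccccc1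
F6 | step 1 | diethyl (2R)-2-(hydroxymethyl)cyclopropane-1,1-dicarboxylate | CCOC(=O)C1(C(=O)OCC)C[C@H]1CO
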